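**Assumption:** the SMILES is read as (4Z,6R,7R,8R,10R) with an (E)-2-methylbut-2-enoate (tiglate) on O8. Germacrane numbering is used throughout (C1 ketone, C2=C3 furanone enol ether, C4=C5, C6–O lactone, C8–O ester, C10 quaternary, C11=C13 exo-methylene).

## Retrosynthetic overview

1. Target ⇒ C8-epimeric macrocyclic alcohol + tiglic acid; a Mitsunobu esterification installs the ester with inversion.
2. Key step: macrocycle ⇒ acyclic, preformed 3(2H)-furanone carrying a C8 aldehyde and a 3-(bromomethyl)butenolide. A Cr(II) Barbier macrocyclisation forms C7–C8, closes the 10-membered carbocycle (9-membered oxa-bridge) last, sets C7 and C8 and unveils the α-methylene lactone. This replaces the usual plan of closing the ring by RCM at C4=C5 or forming the furanone last by transannular cyclisation.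
3. Butenolide ⇒ C6 vinyl carbinol, by acylation with 2-(bromomethyl)acrylic acid and RCM. C6 is fixed by lipase resolution; the Z-C4=C5 olefin is bought in (Z)-3-methylpent-2-en-4-yn-1-ol.
4. Furanone ⇒ lithium acetylide of the enyne + α-hydroxy Weinreb amide, then 5-endo-dig oxa-Michael closure. C10 comes from (S)-lactic acid by Seebach alkylation.
5. Ring order: 3(2H)-furanone → butenolide → macrocycle (which becomes the α-methylene-γ-lactone in the same step).

## Forward route

**Step 1**
Reactants: 1, (Z)-3-methylpent-2-en-4-yn-1-ol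
Product: 2, (Z)-3-methylpent-2-en-4-ynal
Conditions: MnO2 (15 equiv), CH2Cl2, rt; filter, use the solution directly (volatile)
Reagents that add atoms: none
Why: MnO2 allylic oxidation is selective for the allylic alcohol, leaves the terminal alkyne alone and preserves the Z geometry (as in nerol → neral); no stereocentre is involved.

**Step 2**
Reactants: 2, (Z)-3-methylpent-2-en-4-ynal; 3, vinylmagnesium bromide
Product: 4, rac-(Z)-5-methylhepta-1,4-dien-6-yn-3-ol
Conditions: CH2=CHMgBr (1.1 equiv), THF, −78 °C
Reagents that add atoms: vinylmagnesium bromide, C=C[Mg]Br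
Why: Grignard 1,2-addition to the enal is much faster than alkyne deprotonation at −78 °C; the product is racemic at C6.

**Step 3**
Reactants: 4, rac-(Z)-5-methylhepta-1,4-dien-6-yn-3-ol
Product: 5, (3S,4Z)-5-methylhepta-1,4-dien-6-yn-3-ol
Conditions: Novozym 435 (CAL-B), vinyl acetate, MTBE, 30 °C, stop at about 55% conversion; chromatography
Reagents that add atoms: none (vinyl acetate acylates only the discarded R enantiomer)
Why: Lipase kinetic resolution; by the Kazlauskas rule the R enantiomer (large dienynyl versus medium vinyl group) is acylated, leaving the S alcohol in high ee and fixing C6.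

**Step 4**
Reactants: 5, (3S,4Z)-5-methylhepta-1,4-dien-6-yn-3-ol; 6, chlorotriethylsilane
Product: 7, triethyl{[(3S,4Z)-5-methylhepta-1,4-dien-6-yn-3-yl]oxy}silane
Conditions: TESCl, imidazole, CH2Cl2, 0 °C
Reagents that add atoms: chlorotriethylsilane, CC[Si](CC)(CC)Cl
Why: Silyl ether formation; the C6 oxygen must be masked because a free cis-disposed OH would add 5-exo-dig to the ynone of step 9 and give a furan.

**Step 5**
Reactants: 8, (S)-lactic acid; 9, pivaldehyde
Product: 10, (2S,5S)-2-tert-butyl-5-methyl-1,3-dioxolan-4-one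
Conditions: cat. TsOH/H2SO4, pentane, reflux (Dean–Stark); recrystallise at −78 °C
Reagents that add atoms: pivaldehyde, CC(C)(C)C=O
Why: Seebach acetalisation; the cis acetal is favoured and purified by crystallisation, storing the lactate stereocentre in the acetal carbon.

**Step 6**
Reactants: 10, (2S,5S)-2-tert-butyl-5-methyl-1,3-dioxolan-4-one; 11, allyl bromide
Product: 12, (2S,5R)-5-allyl-2-tert-butyl-5-methyl-1,3-dioxolan-4-one
Conditions: LDA, THF, −78 °C; allyl bromide, −78 → −30 °C
Reagents that add atoms: allyl bromide, C=CCBr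
Why: Seebach self-regeneration of stereocentres; the enolate is alkylated anti to the tert-butyl group (>95:5), creating the C10 quaternary centre with the configuration needed (R after unmasking).

**Step 7**
Reactants: 12, (2S,5R)-5-allyl-2-tert-butyl-5-methyl-1,3-dioxolan-4-one; 13, N,O-dimethylhydroxylamine hydrochloride
Product: 14, (R)-2-hydroxy-N-methoxy-N,2-dimethylpent-4-enamide
Conditions: MeNHOMe·HCl (3 equiv), i-PrMgCl (6 equiv), THF, −20 → 0 °C
Reagents that add atoms: N,O-dimethylhydroxylamine hydrochloride, CNOC.Cl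
Why: Weinreb aminolysis of the activated acylal-type lactone; pivaldehyde is expelled and the quaternary centre is not touched.

**Step 8**
Reactants: 14, (R)-2-hydroxy-N-methoxy-N,2-dimethylpent-4-enamide; 15, trimethyl orthoformate
Product: 16, (R)-2-hydroxy-N,4,4-trimethoxy-N,2-dimethylbutanamide
Conditions: O3, CH2Cl2/MeOH, −78 °C; Me2S; then HC(OMe)3, PPTS (cat.), MeOH, rt
Reagents that add atoms: trimethyl orthoformate, COC(OC)OC (with methanol, CO; supplies the two OMe groups)
Why: Ozonolysis followed by immediate acetalisation masks the future C8 aldehyde, so the retro-aldol-prone β-hydroxy aldehyde is never isolated.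

**Step 9**
Reactants: 7, triethyl{[(3S,4Z)-5-methylhepta-1,4-dien-6-yn-3-yl]oxy}silane; 16, (R)-2-hydroxy-N,4,4-trimethoxy-N,2-dimethylbutanamide
Product: 17, (R)-2-(2,2-dimethoxyethyl)-2-methyl-5-[(2Z,4S)-4-(triethylsilyloxy)hexa-2,5-dien-2-yl]furan-3(2H)-one
Conditions: 7 (1.2 equiv), n-BuLi, THF, −78 °C; add 16 pre-treated with i-PrMgCl (1.0 equiv); −78 → 0 °C; then MeOH, rt (one pot); aq. NH4Cl
Reagents that add atoms: none beyond reactants 7 and 16
Why: Weinreb ketone synthesis gives the α′-hydroxy ynone, whose tertiary alkoxide closes by 5-endo-dig oxa-Michael addition to the 3(2H)-furanone; C10 and C6 are spectators.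

**Step 10**
Reactants: 17, the furanone TES ether
Product: 18, (R)-2-(2,2-dimethoxyethyl)-5-[(2Z,4S)-4-hydroxyhexa-2,5-dien-2-yl]-2-methylfuran-3(2H)-one
Conditions: TBAF/AcOH (1:1), THF, 0 °C; use the crude product at once
Reagents that add atoms: none
Why: Buffered fluoride desilylation; near-neutral conditions are chosen because acid or base could let the cis C6–OH attack furanone C3 and aromatise to a furan.

**Step 11**
Reactants: 18, the furanone dienol; 19, 2-(bromomethyl)acrylic acid
Product: 20, (3S,4Z)-5-[(R)-5-(2,2-dimethoxyethyl)-5-methyl-4-oxo-4,5-dihydrofuran-2-yl]hexa-1,4-dien-3-yl 2-(bromomethyl)acrylate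
Conditions: 19 (1.5 equiv), DCC, DMAP (0.1 equiv), CH2Cl2, 0 °C
Reagents that add atoms: 2-(bromomethyl)acrylic acid, C=C(CBr)C(=O)O
Why: Steglich esterification of the secondary alcohol with retention; it also removes the nucleophilicity of O6 for good.

**Step 12**
Reactants: 20, the bis-allylic 2-(bromomethyl)acrylate
Product: 21, (R)-5-{(Z)-1-[(R)-4-(bromomethyl)-5-oxo-2,5-dihydrofuran-2-yl]prop-1-en-2-yl}-2-(2,2-dimethoxyethyl)-2-methylfuran-3(2H)-one
Conditions: Grubbs II (5 mol %), 1,4-benzoquinone (10 mol %), CH2Cl2 (5 mM), 40 °C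
Reagents that add atoms: none (ethylene is lost)
Why: Ring-closing metathesis starts at the terminal vinyl group and closes the five-membered butenolide onto the acrylate; the conjugated trisubstituted C4=C5 and the furanone are inert, and benzoquinone suppresses Ru–H isomerisation at the acidic C6–H.

**Step 13**
Reactants: 21, the bromomethyl butenolide acetal
Product: 22, 2-[(R)-5-{(Z)-1-[(R)-4-(bromomethyl)-5-oxo-2,5-dihydrofuran-2-yl]prop-1-en-2-yl}-2-methyl-3-oxo-2,3-dihydrofuran-2-yl]acetaldehyde
Conditions: Amberlyst-15, acetone/H2O (20:1), rt; use directly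
Reagents that add atoms: water, O
Why: Acid-catalysed acetal hydrolysis; no base is present, so the β-alkoxy aldehyde does not eliminate and C6 does not epimerise.

**Step 14 (key step)**
Reactants: 22, the aldehyde / bromomethyl butenolide
Product: 23, (4Z,6R,7R,8S,10R)-8-hydroxy-1-oxo-3,10-epoxygermacra-2,4,11(13)-trien-12,6-olide (the target skeleton with a free, epimeric C8–OH)
Conditions: CrCl2 (10 equiv), THF, rt, syringe-pump addition over 12 h to 2 mM final concentration; aq. NH4Cl
Reagents that add atoms: none
Why: Intramolecular Nozaki–Hiyama–Kishi/Barbier allylation: the allyl–Cr(III) formed at C13 adds through C7 (SE2′) to the tethered aldehyde, which selects only aldehydes and regenerates the exo-methylene; attack anti to the C6 substituent gives the trans lactone (7R), and a closed chair transition state with the ring-fixed E-allyl unit and an equatorial aldehyde chain gives the anti adduct (8S), the C8 epimer that step 15 inverts.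

**Step 15**
Reactants: 23, the 8-epi alcohol; 24, tiglic acid
Product: 25, atripliciolide tiglate, (4Z,6R,7R,8R,10R)-8-[(E)-2-methylbut-2-enoyloxy]-1-oxo-3,10-epoxygermacra-2,4,11(13)-trien-12,6-olide
Conditions: tiglic acid (3 equiv), PPh3 (3 equiv), DIAD (3 equiv), toluene, 0 °C → rt
Reagents that add atoms: tiglic acid, C/C=C(\C)C(=O)O
Why: Mitsunobu esterification proceeds by SN2 inversion at C8 (8S → 8R) and installs the tiglate in the same operation, under base-free conditions that the α-methylene lactone and furanone tolerate.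

## Compound list

1 | (Z)-3-methylpent-2-en-4-yn-1-ol | OC/C=C(/C)C#C | starting material
2 | (Z)-3-methylpent-2-en-4-ynal | O=C/C=C(/C)C#C | intermediate
3 | vinylmagnesium bromide | C=C[Mg]Br | starting material
4 | rac-(Z)-5-methylhepta-1,4-dien-6-yn-3-ol | OC(C=C)/C=C(/C)C#C | intermediate
5 | (3S,4Z)-5-methylhepta-1,4-dien-6-yn-3-ol | O[C@@H](C=C)/C=C(/C)C#C | intermediate
6 | chlorotriethylsilane | CC[Si](CC)(CC)Cl | starting material
7 | triethyl{[(3S,4Z)-5-methylhepta-1,4-dien-6-yn-3-yl]oxy}silane | CC[Si](CC)(CC)O[C@@H](C=C)/C=C(/C)C#C | intermediate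
8 | (S)-lactic acid | C[C@H](O)C(=O)O | starting material
9 | pivaldehyde | CC(C)(C)C=O | starting material
10 | (2S,5S)-2-tert-butyl-5-methyl-1,3-dioxolan-4-one | C[C@@H]1O[C@H](C(C)(C)C)OC1=O | intermediate
11 | allyl bromide | C=CCBr | starting material
12 | (2S,5R)-5-allyl-2-tert-butyl-5-methyl-1,3-dioxolan-4-one | C[C@]1(CC=C)O[C@H](C(C)(C)C)OC1=O | intermediate
13 | N,O-dimethylhydroxylamine hydrochloride | CNOC.Cl | starting material
14 | (R)-2-hydroxy-N-methoxy-N,2-dimethylpent-4-enamide | CON(C)C(=O)[C@@](C)(CC=C)O | intermediate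
15 | trimethyl orthoformate | COC(OC)OC | starting material
16 | (R)-2-hydroxy-N,4,4-trimethoxy-N,2-dimethylbutanamide | CON(C)C(=O)[C@@](C)(CC(OC)OC)O | intermediate
17 | (R)-2-(2,2-dimethoxyethyl)-2-methyl-5-[(2Z,4S)-4-(triethylsilyloxy)hexa-2,5-dien-2-yl]furan-3(2H)-one | CC[Si](CC)(CC)O[C@@H](C=C)/C=C(/C)C1=CC(=O)[C@@](C)(CC(OC)OC)O1 | intermediate
18 | (R)-2-(2,2-dimethoxyethyl)-5-[(2Z,4S)-4-hydroxyhexa-2,5-dien-2-yl]-2-methylfuran-3(2H)-one | O[C@@H](C=C)/C=C(/C)C1=CC(=O)[C@@](C)(CC(OC)OC)O1 | intermediate
19 | 2-(bromomethyl)acrylic acid | C=C(CBr)C(=O)O | starting material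
20 | (3S,4Z)-5-[(R)-5-(2,2-dimethoxyethyl)-5-methyl-4-oxo-4,5-dihydrofuran-2-yl]hexa-1,4-dien-3-yl 2-(bromomethyl)acrylate | C=C(CBr)C(=O)O[C@@H](C=C)/C=C(/C)C1=CC(=O)[C@@](C)(CC(OC)OC)O1 | intermediate
21 | (R)-5-{(Z)-1-[(R)-4-(bromomethyl)-5-oxo-2,5-dihydrofuran-2-yl]prop-1-en-2-yl}-2-(2,2-dimethoxyethyl)-2-methylfuran-3(2H)-one | O=C1O[C@H](/C=C(/C)C2=CC(=O)[C@@](C)(CC(OC)OC)O2)C=C1CBr | intermediate
22 | 2-[(R)-5-{(Z)-1-[(R)-4-(bromomethyl)-5-oxo-2,5-dihydrofuran-2-yl]prop-1-en-2-yl}-2-methyl-3-oxo-2,3-dihydrofuran-2-yl]acetaldehyde | O=C1O[C@H](/C=C(/C)C2=CC(=O)[C@@](C)(CC=O)O2)C=C1CBr | intermediate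
23 | (4Z,6R,7R,8S,10R)-8-hydroxy-1-oxo-3,10-epoxygermacra-2,4,11(13)-trien-12,6-olide | C=C1C(=O)O[C@@H]2/C=C(/C)C3=CC(=O)[C@@](C)(C[C@H](O)[C@@H]12)O3 | intermediate
24 | tiglic acid, (E)-2-methylbut-2-enoic acid | C/C=C(\C)C(=O)O | starting material
25 | atripliciolide tiglate | C=C1C(=O)O[C@@H]2/C=C(/C)C3=CC(=O)[C@@](C)(C[C@@H](OC(=O)/C(C)=C/C)[C@@H]12)O3 | target

## Step count and risks

**Total steps:** 15.

**Longest linear sequence:** 11 steps (1 → 2 → 4 → 5 → 7 → 17 → 18 → 20 → 21 → 22 → 23 → 25). The branch from 8 (steps 5–8, then 9–15) is also 11.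

**Steps most likely to fail:**

1. **Step 14, Cr(II) Barbier macrocyclisation onto the preformed furanone.** The bridged ring is strained, oligomerisation competes, and the facial selectivity at C7 and C8 in a macrocyclic transition state is predicted, not known.
   Fallback: give up furanone-first ring closure. Run the Barbier intermolecularly (a 5-vinyl-3-(bromomethyl)butenolide with a 5-isopropenyl-furanone aldehyde, Zn/aq. NH4Cl) and close the ring afterwards by RCM at C4=C5.

2. **Step 15, Mitsunobu inversion with tiglic acid.** The macrocyclic secondary alcohol is hindered, elimination towards C7=C8 is possible, and PPh3/betaine can add to the α-methylene lactone.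
   Fallback: oxidise C8–OH to the ketone (DMP) and reduce it (e.g. NaBH4/CeCl3) to the 8β-alcohol, then acylate with tigloyl chloride/DMAP. If step 14 in practice gives the 8β-alcohol directly, acylate it without inversion.

3. **Steps 10–11, handling of dienol 18.** The free C6–OH sits cis to the vinylogous-ester carbon C3 and can cyclise and aromatise to a furan.
   Fallback: build the butenolide before the furanone. Acylate and ring-close the enyne carbinol first (alkyne as its TMS derivative), then join C1–C2 by NHK addition of the derived iodoalkyne to a C1 aldehyde, oxidise, and close the furanone with Au(I), so a free C6–OH never coexists with the furanone.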